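1. Every X charged stands as X, as D, as L, or in a form I can't read, so the percentages in the east run, which is the flask asked about, add up against one fixed charge.

| setting | east | north | flask |
|---|---|---|---|
| X | 0.70 M | 0.70 M | 0.70 M |
| J | 1.26 M | 2.5 M | 1.26 M |
| Q | 0.35 mM | 0.35 mM | 0.35 mM |
| remark | the very flask that is asked about, followed so far | run made earlier |  |
| time |  |  | 15 min |

| run | time / min | L / % | D / % |
|---|---|---|---|
| east | 0.333 | 0.6 | 3.6 |
| east | 1.00 | 2.0 | 15.0 |
| east | 2.00 | 7.4 | 26.2 |
| east | 2.50 | 12.1 | 29.5 |
| north | 1.33 | 4.4 | 22.2 |
| north | 4.00 | 30.6 | 33.9 |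
| north | 6.00 | 51.4 | 28.7 |
| north | 10.0 | 78.4 | 15.2 |

(scatter of a reading: 0.5 percentage points)

* share of L in L plus D at 12 s
* share of L in L plus D at 15 min
* which of L and D there is more of at 15 min

2. D has a feed and a drain, so I need one time for each. In the north run, L gains 27 percentage points between 6.00 min and 10.0 min on a mean D of 21.9 %. That reads as a constant of 0.308 /min, a drain half-life of 2.25 min.

3. In the east run, L plus D reaches 41.6 % at 2.50 min. Taken as first-order loss, that reads 0.215 /min, a feed half-life of 3.22 min.

4. Making of D over using of D starts high and drifts down through one at the peak of D. The drain reads faster than the feed, by a factor of 1.43, so D then falls with its feed, and the drain still shapes that fall. One minus drain half-life over feed half-life, 0.300, is my tail balance: making over using once D falls with its feed.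

5. Running feed and drain in series for the flask, I expect a share of L of 3.08 % at 12 s. At 15 min I expect D 6.93 % and L 89.1 %, a share of 92.8 %.

6. The forecast gives 3.5 %, 78 % and L ahead. It reckons “if each step consumes one J”, so its late share stands below mine.

7. The flask gives 2.18 % and 93.4 %, with L ahead at 90.3 % against 6.36 %, and 46.3 % of its J still there.

    J + Q + Z → Q + D (k = 120 /M²/s)
    D → L (k = 0.00520 /s)
    X + Q ⇌ Q + Z (K = 0.750, k = 14.0 /M/s)

At 15.0 min the flask makes D at 0.373 of the rate it uses it, each step taken net, and my tail balance was 0.300. The half-life of D by its step to L, 2.2 min, is short against 15 min. In the neighbour charged with 0.28 M of X, the balance turns what stands upstream, X 2.23 % and Z 0.249 %, times feed constant over balance times drain constant, into 5.77 % of D, and that flask holds 6.02 %.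

The readings stem from a simulated flask from invented constants; the scatter is artificial.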